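**Retrosynthetic overview**
1. Target 17 ⇒ ring sulfone 11 + (2E,6E,10E)-12-bromofarnesyl acetate 15, joined by sulfone alkylation and reductive desulfonylation; all three E-alkenes are bought in farnesol.
2. Sulfone 11 ⇐ cyclohexene hydroxy acid 7 by hydrogenation, reduction and sulfur installation.
3. Key step: the only carbocycle is closed by an Ireland–Claisen [3,3] rearrangement of δ-lactone 6, which forms the hindered CH–CMe2 bond and transfers the allylic C–O stereocentre to the ring CH.
4. Lactone 6 ⇐ chelation-controlled acetate aldol on β-hydroxy ketone 5, which comes from (S)-α-hydroxy-γ-butyrolactone 1 (L-malic acid chiral pool).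
5. Ring order: temporary δ-lactone, then the cyclohexene (only carbocycle).

Assumption: ring numbering is C1 = CH bearing the chain, C2 = CMe2, C6 = C(Me)OH; the target is (1S,6S) with OH trans to the chain and an all-E chain. Compounds 1 and 12 are treated as commercial.

**Route**

Step 1
Reactants: 1, (S)-α-hydroxy-γ-butyrolactone
Product: 2, (3S)-oxolane-2,3-diol (lactol, anomer mixture)
Conditions: DIBAL-H (2.2 equiv), THF, −78 °C; Rochelle salt
Reagents that add atoms: none
Why: Partial lactone-to-lactol reduction at low temperature (the first equivalent is consumed by the free OH); the carbinol stereocentre is untouched.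

Step 2
Reactants: 2, lactol
Product: 3, (3S)-5-methylhex-4-ene-1,3-diol
Conditions: i-PrPPh3I, n-BuLi (3.2 equiv ylide), THF, −78 °C → rt
Reagents that add atoms: isopropyltriphenylphosphonium iodide, CC(C)[P+](c1ccccc1)(c1ccccc1)c1ccccc1.[I-]
Why: Wittig olefination of the ring-opened hydroxy aldehyde with a symmetric ylide (no E/Z issue); the α-oxido aldehyde does not epimerise.

Step 3
Reactants: 3, diol
Product: 4, (3S)-3-hydroxy-5-methylhex-4-enoic acid
Conditions: TEMPO (cat.), PhI(OAc)2, MeCN/H2O, 0 °C → rt
Reagents that add atoms: water, O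
Why: Oxoammonium (TEMPO/BAIB) oxidation is selective for the primary alcohol over the secondary allylic alcohol and the alkene.

Step 4
Reactants: 4, hydroxy acid
Product: 5, (4S)-4-hydroxy-6-methylhept-5-en-2-one
Conditions: MeLi (3.5 equiv), THF, 0 °C → rt; TMSCl then aq. NH4Cl
Reagents that add atoms: methyllithium, [Li]C
Why: MeLi adds to the lithium carboxylate to give a stable gem-dialkoxide that collapses to the methyl ketone only on work-up.

Step 5
Reactants: 5, β-hydroxy ketone
Product: 6, (4S,6S)-4-hydroxy-4-methyl-6-(2-methylprop-1-en-1-yl)oxan-2-one (OH cis to the alkenyl group)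
Conditions: i-PrMgCl (1.0 equiv), THF, −78 °C; LiCH2CO2Et (LDA/EtOAc, 2.5 equiv), −78 °C; then PPTS (cat.), PhH, 50 °C
Reagents that add atoms: ethyl acetate, CCOC(C)=O
Why: Chelation-controlled 1,3-induction in an acetate aldol: the β-alkoxide and ketone chelate the metal with the alkenyl group equatorial, the enolate attacks axially to set the tertiary carbinol (4S), and the δ-hydroxy ester then lactonises.

Step 6 (key step)
Reactants: 6, lactone
Product: 7, (1S,6S)-6-hydroxy-2,2,6-trimethylcyclohex-3-ene-1-carboxylic acid
Conditions: LDA (2.3 equiv), TMSCl/Et3N, THF, −78 °C → rt; PhMe, 110 °C; 1 M HCl/THF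
Reagents that add atoms: none
Why: Ireland–Claisen [3,3]-sigmatropic rearrangement of the lactone silyl ketene acetal through the enforced boat transition state forms the C1–C2 bond and the carbocycle on the alkenyl face, so the (6S) C–O centre is transferred to C1 (S) and the existing tertiary carbinol ends up trans to CO2H.

Step 7
Reactants: 7, cyclohexene acid
Product: 8, (1S,2S)-2-hydroxy-2,6,6-trimethylcyclohexane-1-carboxylic acid
Conditions: H2 (1–3 atm), 10% Pd/C, EtOAc, rt
Reagents that add atoms: none
Why: Catalytic hydrogenation of the only alkene, done before the polyene chain is attached; no stereocentre is affected.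

Step 8
Reactants: 8, hydroxy acid
Product: 9, (1S,2R)-2-(hydroxymethyl)-1,3,3-trimethylcyclohexan-1-ol
Conditions: LiAlH4, THF, reflux
Reagents that add atoms: none
Why: Hydride reduction of the acid to the primary alcohol; C1 is not epimerisable under these conditions.

Step 9
Reactants: 9, diol
Product: 10, (1S,2S)-1,3,3-trimethyl-2-[(phenylsulfanyl)methyl]cyclohexan-1-ol
Conditions: PhSSPh, n-Bu3P, pyridine, 60 °C
Reagents that add atoms: diphenyl disulfide, c1ccccc1SSc1ccccc1
Why: Hata thioetherification activates only the primary alcohol as an alkoxyphosphonium, which thiolate displaces by SN2; the tertiary OH is inert.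

Step 10
Reactants: 10, sulfide
Product: 11, (1S,2S)-1,3,3-trimethyl-2-[(phenylsulfonyl)methyl]cyclohexan-1-ol
Conditions: 30% H2O2, (NH4)6Mo7O24 (cat.), EtOH, 0 °C → rt
Reagents that add atoms: hydrogen peroxide, OO
Why: Molybdate-catalysed sulfide-to-sulfone oxidation; no other oxidisable group is present.

Step 11
Reactants: 12, (2E,6E)-farnesol
Product: 13, (2E,6E)-farnesyl acetate
Conditions: Ac2O, pyridine, DMAP (cat.), CH2Cl2, rt
Reagents that add atoms: acetic anhydride, CC(=O)OC(C)=O
Why: Acetylation protects the allylic alcohol and deactivates the C2 alkene towards the next oxidation.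

Step 12
Reactants: 13, farnesyl acetate
Product: 14, (2E,6E,10E)-12-hydroxy-3,7,11-trimethyldodeca-2,6,10-trien-1-yl acetate
Conditions: SeO2 (cat.), t-BuOOH, salicylic acid (cat.), CH2Cl2, rt; NaBH4, MeOH, 0 °C (reduces over-oxidised enal)
Reagents that add atoms: selenium dioxide, O=[Se]=O; tert-butyl hydroperoxide, CC(C)(C)OO
Why: Sharpless-type SeO2 allylic oxidation (ene, then [2,3]-shift) selectively hydroxylates the (E)-methyl of the terminal, most electron-rich alkene.

Step 13
Reactants: 14, allylic alcohol
Product: 15, (2E,6E,10E)-12-bromo-3,7,11-trimethyldodeca-2,6,10-trien-1-yl acetate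
Conditions: CBr4, PPh3, CH2Cl2, 0 °C
Reagents that add atoms: carbon tetrabromide, BrC(Br)(Br)Br
Why: Appel bromination of the primary allylic alcohol proceeds without allylic transposition or loss of E geometry.

Step 14
Reactants: 11, sulfone; 15, allylic bromide
Product: 16, (2E,6E,10E)-13-[(1S,2S)-2-hydroxy-2,6,6-trimethylcyclohexyl]-3,7,11-trimethyl-13-(phenylsulfonyl)trideca-2,6,10-trien-1-yl acetate (mixture of epimers at the sulfone carbon, removed in step 15)
Conditions: n-BuLi (2.1 equiv), THF/DMPU, −78 °C; then 15, −78 → −20 °C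
Reagents that add atoms: none (both partners are the listed reactants)
Why: Julia-type SN2 alkylation of the alkoxide/α-sulfonyl dianion with the primary allylic bromide forms the last C–C bond with E geometry retained.

Step 15
Reactants: 16, coupled sulfone
Product: 17, preluffariellolide A
Conditions: 6% Na(Hg), Na2HPO4, MeOH/THF, −20 °C; then K2CO3, MeOH, rt (one pot)
Reagents that add atoms: none
Why: Reductive desulfonylation of the homoallylic (non-allylic) sulfone leaves the alkenes in place, and methanolysis removes the acetate.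

**Compound list**
1 | (S)-α-hydroxy-γ-butyrolactone | O[C@H]1CCOC1=O | starting material
2 | (3S)-oxolane-2,3-diol | O[C@H]1CCOC1O | intermediate
3 | (3S)-5-methylhex-4-ene-1,3-diol | O[C@H](C=C(C)C)CCO | intermediate
4 | (3S)-3-hydroxy-5-methylhex-4-enoic acid | O[C@H](C=C(C)C)CC(=O)O | intermediate
5 | (4S)-4-hydroxy-6-methylhept-5-en-2-one | O[C@H](C=C(C)C)CC(C)=O | intermediate
6 | (4S,6S)-4-hydroxy-4-methyl-6-(2-methylprop-1-en-1-yl)oxan-2-one | O=C1C[C@@](C)(O)C[C@@H](C=C(C)C)O1 | intermediate
7 | (1S,6S)-6-hydroxy-2,2,6-trimethylcyclohex-3-ene-1-carboxylic acid | OC(=O)[C@H]1C(C)(C)C=CC[C@]1(C)O | intermediate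
8 | (1S,2S)-2-hydroxy-2,6,6-trimethylcyclohexane-1-carboxylic acid | OC(=O)[C@H]1C(C)(C)CCC[C@]1(C)O | intermediate
9 | (1S,2R)-2-(hydroxymethyl)-1,3,3-trimethylcyclohexan-1-ol | OC[C@H]1C(C)(C)CCC[C@]1(C)O | intermediate
10 | (1S,2S)-1,3,3-trimethyl-2-[(phenylsulfanyl)methyl]cyclohexan-1-ol | C(Sc1ccccc1)[C@H]2C(C)(C)CCC[C@]2(C)O | intermediate
11 | (1S,2S)-1,3,3-trimethyl-2-[(phenylsulfonyl)methyl]cyclohexan-1-ol | O=S(=O)(C[C@H]1C(C)(C)CCC[C@]1(C)O)c1ccccc1 | intermediate
12 | (2E,6E)-farnesol | OC/C=C(\C)CC/C=C(\C)CCC=C(C)C | starting material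
13 | (2E,6E)-farnesyl acetate | CC(=O)OC/C=C(\C)CC/C=C(\C)CCC=C(C)C | intermediate
14 | (2E,6E,10E)-12-hydroxyfarnesyl acetate | CC(=O)OC/C=C(\C)CC/C=C(\C)CC/C=C(\C)CO | intermediate
15 | (2E,6E,10E)-12-bromofarnesyl acetate | CC(=O)OC/C=C(\C)CC/C=C(\C)CC/C=C(\C)CBr | intermediate
16 | coupled sulfone acetate (epimers at the sulfone carbon) | CC(=O)OC/C=C(\C)CC/C=C(\C)CC/C=C(\C)CC([C@H]1C(C)(C)CCC[C@]1(C)O)S(=O)(=O)c1ccccc1 | intermediate
17 | preluffariellolide A, (2E,6E,10E)-13-[(1S,2S)-2-hydroxy-2,6,6-trimethylcyclohexyl]-3,7,11-trimethyltrideca-2,6,10-trien-1-ol | C/C(=C\CO)CC/C=C(\C)CC/C=C(\C)CC[C@H]1C(C)(C)CCC[C@]1(C)O | target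

**Step count**
Total steps: 15. Longest linear sequence: 12 (steps 1–10, 14, 15); the farnesyl branch is 3 steps.

**Three steps most likely to fail**
- **Step 6 (Ireland–Claisen ring closure).** The boat transition state must build a quaternary carbon next to a fully substituted centre, and silyl ketene acetal decomposition or allylic ionisation could compete. Fallback: form the same C1–C2 bond by an acyclic chair Ireland–Claisen of the (S)-4-methylpent-3-en-2-yl ester (alcohol from ethyl (S)-lactate) of a 3-silyloxy-3-methylhex-5-enoic acid, then close the ring by ring-closing metathesis and hydrogenate.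
- **Step 5 (1,3-induction in the acetate aldol).** A modest diastereomer ratio or retro-aldol of 5 would cost material; the C4 epimers are separable at the lactone stage. Fallback: protect the carbinol as its PMB ether and run a Lewis-acid chelated (MgBr2·OEt2) Mukaiyama aldol with the silyl ketene acetal of ethyl acetate, then DDQ and lactonisation.
- **Step 14 (alkylation of the hindered sulfone dianion with the acetate present).** Slow alkylation or acyl transfer is possible. Fallback: oxidise 9 to the aldehyde, methylenate, hydroborate with 9-BBN and join by B-alkyl Suzuki coupling to the (E)-vinyl iodide of the C14 chain (from a geraniol-derived alkyne by Negishi carboalumination/iodination), which removes the sulfone chemistry altogether.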